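## Retrosynthetic overview

1. Target 25 ⇐ acetylation ⇐ hydroxyl-directed 4,5-epoxidation ⇐ C6 ketone reduction ⇐ O-angeloylation of (3R,7R)-3-hydroxygermacra-1(10)E,4E-dien-6-one 19.
2. 19 ⇐ catalyst-controlled reduction at C3 plus C7 equilibration of the E,E-enedione 17 ⇐ Z→E correction of the Z-enedione 13 (1,4-reduction, selenenylation, syn-elimination).
3. Ten-membered ring 13 ⇐ anionic oxy-Cope ring expansion (C1–C6 cleaved, C8–C9 formed) of the trans-1,2-dialkenylcyclohexenol 11.
4. 11 ⇐ alkoxide-directed conjugate isopropenylation of p-quinol 9 ⇐ alkenyllithium addition to quinone monoketal 3 ⇐ oxidative dearomatization of m-cresol (key step; the six arene carbons become C1–C6).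
5. Ring order: arene ring (bought) → dearomatized six-membered ring (step 1) → ten-membered ring (step 5) → oxirane (step 10).

Assumption: ten-membered-ring compounds carry germacrane numbering (C1=C10 olefin, CH3 on C4 and C10, isopropyl on C7); compounds 9, 11, 13 and 17 are racemic and absolute configuration is first fixed in step 7.

## Route

**Step 1**
Reactants: 1 m-cresol (3-methylphenol)
Product: 3 4,4-dimethoxy-3-methylcyclohexa-2,5-dien-1-one, via 4-methoxy-3-methylphenol 2 (not isolated)
Conditions: PhI(OAc)2 (2.2 equiv), MeOH, 0 → 23 °C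
Reagents that add atoms: methanol (CO)
Why: Oxidative dearomatization of a phenol by a trivalent-iodine reagent, in which para-methoxylation is followed by a second two-electron oxidation that traps methanol again, gives the p-quinone monoketal with the ketal para to the former OH and next to the methyl group; no stereocentre is formed.

**Step 2**
Reactants: 4 3-methylbutan-2-one; 5 2,4,6-tri(propan-2-yl)benzenesulfonohydrazide
Product: 6 N'-(3-methylbutan-2-ylidene)-2,4,6-tri(propan-2-yl)benzenesulfonohydrazide
Conditions: HCl (cat.), MeOH, 23 °C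
Reagents that add atoms: none
Why: Acid-catalysed condensation of a ketone and an arylsulfonylhydrazide gives the hydrazone needed for a Shapiro reaction; no stereocentre is formed.

**Step 3**
Reactants: 6 trisylhydrazone of 3-methylbutan-2-one; 3 4,4-dimethoxy-3-methylcyclohexa-2,5-dien-1-one
Product: 9 4-hydroxy-2-methyl-4-(3-methylbut-1-en-2-yl)cyclohexa-2,5-dien-1-one (racemic), via (3-methylbut-1-en-2-yl)lithium 7 (not isolated), via ketal carbinol 8 (not isolated)
Conditions: n-BuLi (2.1 equiv), N,N,N',N'-tetramethylethylenediamine, THF, −78 → 0 °C; then 3, −78 °C; aq. NH4Cl; then AcOH–H2O (4:1), 23 °C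
Reagents that add atoms: water (O)
Why: Shapiro reaction in which the hydrazone dianion, formed at the less hindered methyl group, loses sulfinate and N2 to give vinyllithium 7, which adds 1,2 to the dienone carbonyl, and mild aqueous acid then unmasks the ketal to the p-quinol; the carbinol stereocentre is racemic and is erased in step 5.

**Step 4**
Reactants: 9 p-quinol; 10 isopropenylmagnesium bromide (prop-1-en-2-ylmagnesium bromide)
Product: 11 rac-(4R,5R)-4-hydroxy-2-methyl-4-(3-methylbut-1-en-2-yl)-5-(prop-1-en-2-yl)cyclohex-2-en-1-one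
Conditions: 10 (3.0 equiv), THF, −78 → 0 °C; aq. NH4Cl
Reagents that add atoms: none
Why: Alkoxide-directed conjugate addition of a Grignard reagent to a p-quinol, in which the bromomagnesium alkoxide delivers isopropenyl to the β-carbon of the unsubstituted enone arm (the α-methyl arm is less electrophilic) on the face syn to oxygen, so that OH and isopropenyl are cis and the two alkenyl groups trans (relative configuration only).

**Step 5**
Reactants: 11 trans-dialkenyl hydroxy enone
Product: 13 (1(10)E,4Z)-germacra-1(10),4-diene-3,6-dione (racemic at C7), via ring-expanded dipotassium bis-enolate 12 (not isolated)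
Conditions: KH (2.5 equiv), 18-crown-6, THF, 0 → 45 °C; then aq. NH4Cl, −78 °C
Reagents that add atoms: none
Why: Anionic oxy-Cope rearrangement of the potassium alkoxide through a chair transition state with both ring bonds equatorial cleaves C1–C6 and forms C8–C9, which gives the ten-membered ring with the new C1=C10 olefin E while the olefin inherited from the six-membered ring stays Z; the C3 ketone is held as its enolate so that no transannular aldol occurs, both old stereocentres are destroyed and C7 is formed racemic on protonation.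

**Step 6**
Reactants: 13 Z-enedione
Product: 17 (1(10)E,4E)-germacra-1(10),4-diene-3,6-dione (racemic at C7), via potassium C3–C4 enolate 14 (not isolated), via 4-phenylselanyl diketone 15 (not isolated), via selenoxide 16 (not isolated)
Conditions: K[HB(s-Bu)3] (1.05 equiv), THF, −78 °C; PhSeBr, −78 °C; then NaIO4, NaHCO3, THF–MeOH–H2O, 0 → 23 °C
Reagents that add atoms: none
Why: 1,4-Reduction by a bulky borohydride puts hydride on the unhindered C5 and gives the C3–C4 enolate regiospecifically, α-selenenylation places selenium on C4, and selenoxide syn-elimination toward the C5 hydrogens (acidified by the C6 carbonyl) rebuilds the enedione through the anticlinal ring torsion that ten-membered rings prefer in syn-eliminations and that avoids eclipsing the two acyl groups, so the 4,5-olefin is formed E.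

**Step 7**
Reactants: 17 E,E-enedione
Product: 19 (3R,7R,1(10)E,4E)-3-hydroxygermacra-1(10),4-dien-6-one, via C7-epimeric hydroxy enone 18 (not isolated)
Conditions: (S)-1-methyl-3,3-diphenyltetrahydro-1H,3H-pyrrolo[1,2-c][1,3,2]oxazaborole (0.2 equiv), catecholborane (1.3 equiv), toluene, −78 °C; MeOH–H2O; then K2CO3 (0.3 equiv), MeOH, 23 °C
Reagents that add atoms: none
Why: Corey–Bakshi–Shibata reduction in which the (S)-oxazaborolidine delivers hydride to the less hindered C3 carbonyl with the α-methylvinyl group as the large substituent, giving the (3R)-alcohol under catalyst control, after which base equilibrates the C7 centre α to the remaining ketone toward the epimer that has both the C3 oxygen and the C7 isopropyl group pseudo-equatorial on the crown conformer (7R).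

**Step 8**
Reactants: 19 hydroxy enone; 20 angelic acid ((2Z)-2-methylbut-2-enoic acid)
Product: 22 (3R,7R,1(10)E,4E)-6-oxogermacra-1(10),4-dien-3-yl (2Z)-2-methylbut-2-enoate, via angelic 2,4,6-trichlorobenzoic anhydride 21 (not isolated)
Conditions: 20 (1.5 equiv), 2,4,6-trichlorobenzoyl chloride (1.5 equiv), Et3N, toluene, 23 °C; then 19, 60 °C
Reagents that add atoms: none
Why: Yamaguchi-type esterification through the mixed anhydride without a nucleophilic catalyst acylates the only free hydroxyl and keeps the Z geometry of the angelate; no stereocentre is touched.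

**Step 9**
Reactants: 22 keto angelate
Product: 23 (3R,6S,7R,1(10)E,4E)-6-hydroxygermacra-1(10),4-dien-3-yl (2Z)-2-methylbut-2-enoate
Conditions: Li[HB(s-Bu)3] (1.2 equiv), THF, −78 °C; aq. NH4Cl
Reagents that add atoms: none
Why: Substrate-controlled 1,2-reduction of a β,β-disubstituted enone in which the bulky hydride attacks the C6 carbonyl from the ring periphery beside the pseudo-equatorial isopropyl group, as in the reduction of menthone to neomenthol, giving the (6S)-alcohol cis to the isopropyl group while the ester survives at −78 °C.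

**Step 10**
Reactants: 23 allylic alcohol
Product: 24 (3R,4R,5R,6S,7R,1(10)E)-4,5-epoxy-6-hydroxygermacr-1(10)-en-3-yl (2Z)-2-methylbut-2-enoate
Conditions: VO(acac)2 (5 mol %), t-BuOOH (1.5 equiv, decane), CH2Cl2, 0 °C
Reagents that add atoms: tert-butyl hydroperoxide (CC(C)(C)OO)
Why: Hydroxyl-directed epoxidation by a vanadium alkylperoxide bound to the C6 alkoxide touches only the allylic 4,5-olefin and delivers oxygen to the face syn to the hydroxyl in the rotamer that avoids A(1,3) strain with the cis C4 methyl group (threo product), which fixes (4R,5R) and the trans oxirane.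

**Step 11**
Reactants: 24 epoxy alcohol
Product: 25 (3R,4R,5R,6S,7R,1(10)E)-6-acetoxy-4,5-epoxygermacr-1(10)-en-3-yl (2Z)-2-methylbut-2-enoate (target CNP0180504.5)
Conditions: Ac2O, pyridine, 4-(dimethylamino)pyridine (cat.), CH2Cl2, 0 → 23 °C
Reagents that add atoms: acetic anhydride (CC(=O)OC(C)=O)
Why: Nucleophile-catalysed acetylation of the secondary alcohol under basic conditions leaves the acid-sensitive epoxy-germacrene and the angelate untouched and retains configuration.

## Compound list

1 | m-cresol (3-methylphenol) | Cc1cccc(O)c1 | starting material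
2 | 4-methoxy-3-methylphenol | COc1ccc(O)cc1C | intermediate
3 | 4,4-dimethoxy-3-methylcyclohexa-2,5-dien-1-one | COC1(OC)C=CC(=O)C=C1C | intermediate
4 | 3-methylbutan-2-one | CC(C)C(C)=O | starting material
5 | 2,4,6-tri(propan-2-yl)benzenesulfonohydrazide | CC(C)c1cc(C(C)C)c(S(=O)(=O)NN)c(C(C)C)c1 | starting material
6 | N'-(3-methylbutan-2-ylidene)-2,4,6-tri(propan-2-yl)benzenesulfonohydrazide | CC(C)C(C)=NNS(=O)(=O)c1c(C(C)C)cc(C(C)C)cc1C(C)C | intermediate
7 | (3-methylbut-1-en-2-yl)lithium | [Li]C(=C)C(C)C | intermediate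
8 | 4,4-dimethoxy-3-methyl-1-(3-methylbut-1-en-2-yl)cyclohexa-2,5-dien-1-ol (racemic) | COC1(OC)C=CC(O)(C(=C)C(C)C)C=C1C | intermediate
9 | 4-hydroxy-2-methyl-4-(3-methylbut-1-en-2-yl)cyclohexa-2,5-dien-1-one (racemic) | O=C1C=CC(O)(C(=C)C(C)C)C=C1C | intermediate
10 | isopropenylmagnesium bromide | CC(=C)[Mg]Br | starting material
11 | rac-(4R,5R)-4-hydroxy-2-methyl-4-(3-methylbut-1-en-2-yl)-5-(prop-1-en-2-yl)cyclohex-2-en-1-one (OH cis to isopropenyl) | O=C1C[C@H](C(C)=C)[C@@](O)(C(=C)C(C)C)C=C1C | intermediate
12 | dipotassium (1(10)E,4Z)-germacra-1(10),2,4,6-tetraene-3,6-bis(olate) | [K+].[K+].[O-]C1=C/C=C(\C)CCC(C(C)C)=C([O-])/C=C1/C | intermediate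
13 | (1(10)E,4Z)-germacra-1(10),4-diene-3,6-dione (racemic at C7) | O=C1C/C=C(\C)CCC(C(C)C)C(=O)/C=C1/C | intermediate
14 | potassium (1(10)E)-6-oxogermacra-1(10),3-dien-3-olate | [K+].[O-]C1=C(C)CC(=O)C(C(C)C)CC/C(C)=C/C1 | intermediate
15 | (1(10)E)-4-(phenylselanyl)germacr-1(10)-ene-3,6-dione | O=C1C/C=C(\C)CCC(C(C)C)C(=O)CC1(C)[Se]c1ccccc1 | intermediate
16 | (1(10)E)-4-(phenylseleninyl)germacr-1(10)-ene-3,6-dione | O=C1C/C=C(\C)CCC(C(C)C)C(=O)CC1(C)[Se](=O)c1ccccc1 | intermediate
17 | (1(10)E,4E)-germacra-1(10),4-diene-3,6-dione (racemic at C7) | O=C1C/C=C(\C)CCC(C(C)C)C(=O)/C=C1\C | intermediate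
18 | (3R,7S,1(10)E,4E)-3-hydroxygermacra-1(10),4-dien-6-one | O[C@@H]1C/C=C(\C)CC[C@@H](C(C)C)C(=O)/C=C1\C | intermediate
19 | (3R,7R,1(10)E,4E)-3-hydroxygermacra-1(10),4-dien-6-one | O[C@@H]1C/C=C(\C)CC[C@H](C(C)C)C(=O)/C=C1\C | intermediate
20 | angelic acid ((2Z)-2-methylbut-2-enoic acid) | C/C=C(/C)C(=O)O | starting material
21 | (2Z)-2-methylbut-2-enoic 2,4,6-trichlorobenzoic anhydride | C/C=C(/C)C(=O)OC(=O)c1c(Cl)cc(Cl)cc1Cl | intermediate
22 | (3R,7R,1(10)E,4E)-6-oxogermacra-1(10),4-dien-3-yl (2Z)-2-methylbut-2-enoate | C/C=C(/C)C(=O)O[C@@H]1C/C=C(\C)CC[C@H](C(C)C)C(=O)/C=C1\C | intermediate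
23 | (3R,6S,7R,1(10)E,4E)-6-hydroxygermacra-1(10),4-dien-3-yl (2Z)-2-methylbut-2-enoate | C/C=C(/C)C(=O)O[C@@H]1C/C=C(\C)CC[C@H](C(C)C)[C@H](O)/C=C1\C | intermediate
24 | (3R,4R,5R,6S,7R,1(10)E)-4,5-epoxy-6-hydroxygermacr-1(10)-en-3-yl (2Z)-2-methylbut-2-enoate | C/C=C(/C)C(=O)O[C@@H]1C/C=C(\C)CC[C@H](C(C)C)[C@H](O)[C@H]2O[C@@]21C | intermediate
25 | (3R,4R,5R,6S,7R,1(10)E)-6-acetoxy-4,5-epoxygermacr-1(10)-en-3-yl (2Z)-2-methylbut-2-enoate | C/C=C(/C)C(=O)O[C@@H]1C/C=C(\C)CC[C@H](C(C)C)[C@H](OC(C)=O)[C@H]2O[C@@]21C | target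

## Step count and weak points

Total step count: 11. Longest linear sequence: 10 steps (steps 1 and 3–11, from m-cresol).

**Step 5 (oxy-Cope with the enone in place; the Z-enedione 13 is sensitive to base and to transannular aldol closure).**
The fallback sets out from 11 and comes back at 17. Compound 11 is first reduced in the 1,4-sense by hydrosilylation (Et3SiH, RhCl(PPh3)3, benzene, 50 °C) to the triethylsilyl enol ether F1. KH and 18-crown-6 then bring about the oxy-Cope rearrangement to the ten-membered keto silyl enol ether F2, a masked 1,4-diketone that cannot undergo aldol closure. PhSeCl at −78 °C selenenylates the silyl enol ether at C4 to give 15, and NaIO4 takes 15 on to 17 as in step 6.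

**Step 6 (regioselective 1,4-reduction and E-selective syn-elimination).**
The fallback sets out from 13 and comes back at 17. If the elimination returns the Z olefin, the geometry is inverted stereospecifically. NaBH4/CeCl3·7H2O reduces 13 to the (4Z)-ene-3,6-diol F3 (diol diastereomers are irrelevant). VO(acac)2 and t-BuOOH give the cis-4,5-epoxy diol F4. LiPPh2 opens the oxirane at C5 with inversion, and quaternisation with MeI triggers syn-elimination of the phosphine oxide to give the (4E)-ene-3,6-diol F5. MnO2 then oxidises both allylic alcohols to 17.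

**Step 7 (site-selective catalyst-controlled reduction and, above all, the thermodynamic C7 equilibration, whose bias may be modest).**
The fallback sets out from 18 (the unequilibrated mixture with 19) and comes back at 22. Without base treatment the mixture is acylated as in step 8, so that 19 gives 22 and 18 gives the (3R,7S)-keto angelate F6. The mixture is reduced as in step 9, and chromatography separates 23 from its diastereomer, the (3R,6R,7S)-hydroxy angelate F7. F7 is oxidised back to F6 with Dess–Martin periodinane, and F6 is epimerised at C7 with 1,8-diazabicyclo[5.4.0]undec-7-ene in CH2Cl2 to 22, which re-enters step 9.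

## Further compounds

F1 | step 5 | 3-methyl-1-(3-methylbut-1-en-2-yl)-6-(prop-1-en-2-yl)-4-[(triethylsilyl)oxy]cyclohex-3-en-1-ol (racemic, OH cis to isopropenyl) | CC[Si](CC)(CC)OC1=C(C)C[C@](O)(C(=C)C(C)C)[C@@H](C(C)=C)C1
F2 | step 5 | (1(10)E)-3-[(triethylsilyl)oxy]germacra-1(10),3-dien-6-one (C2 and C5 cis on the 3,4-olefin, racemic) | CC[Si](CC)(CC)O/C1=C(\C)CC(=O)C(C(C)C)CC/C(C)=C/C1
F3 | step 6 | (1(10)E,4Z)-germacra-1(10),4-diene-3,6-diol (diastereomer mixture) | OC1C/C=C(\C)CCC(C(C)C)C(O)/C=C1/C
F4 | step 6 | (1(10)E)-cis-4,5-epoxygermacr-1(10)-ene-3,6-diol (C3 and C6 cis across the oxirane, diastereomer mixture) | OC1C/C=C(\C)CCC(C(C)C)C(O)[C@@H]2O[C@@]21C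
F5 | step 6 | (1(10)E,4E)-germacra-1(10),4-diene-3,6-diol (diastereomer mixture) | OC1C/C=C(\C)CCC(C(C)C)C(O)/C=C1\C
F6 | step 7 | (3R,7S,1(10)E,4E)-6-oxogermacra-1(10),4-dien-3-yl (2Z)-2-methylbut-2-enoate | C/C=C(/C)C(=O)O[C@@H]1C/C=C(\C)CC[C@@H](C(C)C)C(=O)/C=C1\C
F7 | step 7 | (3R,6R,7S,1(10)E,4E)-6-hydroxygermacra-1(10),4-dien-3-yl (2Z)-2-methylbut-2-enoate | C/C=C(/C)C(=O)O[C@@H]1C/C=C(\C)CC[C@@H](C(C)C)[C@@H](O)/C=C1\C
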